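**Strategy.** Gustastatin is cut at its depside ester into a ring A salicylic acid and a ring B phenol. Everything rests on the C6–CH2 bond of ring A: C6 is the only free carbon ortho to the C1 carboxyl, because C2 carries oxygen. One carboxylate-directed C–H acylmethylation joins purchased 2,4-dimethoxybenzoic acid to a hexanoyl sulfoxonium ylide and closes a temporary enol lactone from the carboxyl oxygen to the ketone carbon. The complete 2-oxoheptyl arm thus arrives as a 3-pentylisocoumarin that keeps acid and ketone locked up until needed. Peri-selective demethylation, lactone opening, ketalisation and carbodiimide coupling with a ring B phenol made from methyl orsellinate finish the synthesis.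

Key step: step 2

Remark on the chemistry: the target has no stereocentre; the ring A 2-hydroxyl, hydrogen-bonded to the neighbouring carbonyl, is assumed to stay inert in the carboxylate alkylation and the carbodiimide coupling, and N-methoxy-N-methylhexanamide is made in house from hexanoyl chloride.

**Route**

Step 1
Reactants: 1 hexanoyl chloride; 2 trimethylsulfoxonium iodide
Product: 4 1-[dimethyl(oxo)-λ6-sulfanylidene]heptan-2-one, via dimethylsulfoxonium methylide 3 (not isolated)
Conditions: 2 (3 equiv), KOtBu (3 equiv), THF, reflux; then 1 (1 equiv), 0 °C → rt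
Reagents that add atoms: none
Why: Acylation of a sulfur ylide, in which methylide 3 adds to the acid chloride and a second equivalent removes the now acidic α-proton, should give the carbonyl-stabilised sulfoxonium ylide, which does not react further.

Step 2
Reactants: 5 2,4-dimethoxybenzoic acid; 4 1-[dimethyl(oxo)-λ6-sulfanylidene]heptan-2-one
Product: 7 6,8-dimethoxy-3-pentylisochromen-1-one, via 2,4-dimethoxy-6-(2-oxoheptyl)benzoic acid 6 (not isolated)
Conditions: [Cp*RhCl2]2 (4 mol %), AgSbF6 (16 mol %), NaOAc (30 mol %), (CF3)2CHOH, 80 °C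
Reagents that add atoms: none
Why: The carboxylate of 5 binds the cationic Cp*Rh centre (trivalent rhodium) and directs concerted metalation–deprotonation of the C6–H bond to a five-membered rhodacycle; 4 then binds through carbon, loses dimethyl sulfoxide to give a rhodium carbene, and migratory insertion followed by protodemetalation releases keto acid 6. The closest known reaction type is the carboxylate-directed C–H acylmethylation and annulation of benzoic acids with sulfoxonium ylides under [Cp*RhCl2]2 or [RuCl2(p-cymene)]2 catalysis, which gives 3-substituted isocoumarins. The pyranone ring closes in the acidic medium by 6-exo-trig addition of the carboxyl oxygen to the ketone carbon, followed by loss of water from the lactol. No stereocentre is formed. The step needs site selectivity and single alkylation: the C2 methoxy group leaves C6 as the only ortho C–H, and lactonisation removes the directing carboxylate after one insertion.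

Step 3
Reactants: 7 6,8-dimethoxy-3-pentylisochromen-1-one
Product: 8 8-hydroxy-6-methoxy-3-pentylisochromen-1-one
Conditions: BCl3 (1.5 equiv), CH2Cl2, −78 → 0 °C; aq. work-up
Reagents that add atoms: none
Why: In this chelation-controlled Lewis acid ether cleavage, BCl3 bridges the lactone carbonyl and the peri C8 methoxy oxygen in a six-membered chelate, so chloride should remove only that methyl group and leave the remote C6 methyl ether.

Step 4
Reactants: 8 8-hydroxy-6-methoxy-3-pentylisochromen-1-one
Product: 10 benzyl 2-hydroxy-4-methoxy-6-(2-oxoheptyl)benzoate, via 2-hydroxy-4-methoxy-6-(2-oxoheptyl)benzoic acid 9 (not isolated)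
Conditions: KOH (5 equiv), EtOH/H2O, reflux; 1 M HCl to pH 3, 0 °C, EtOAc extraction; then BnBr (1.1 equiv), KHCO3 (1.5 equiv), DMF, rt
Reagents that add atoms: potassium hydroxide, [K+].[OH-]; benzyl bromide, BrCc1ccccc1
Why: Lactone saponification is irreversible because it ends at the carboxylate and the ketone, and the crude acid should then undergo SN2 O-benzylation at the carboxylate only, since KHCO3 ionises neither the hydrogen-bonded 2-hydroxyl nor the ketone α-positions.

Step 5
Reactants: 10 benzyl 2-hydroxy-4-methoxy-6-(2-oxoheptyl)benzoate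
Product: 11 benzyl 2-hydroxy-4-methoxy-6-[(2-pentyl-1,3-dioxolan-2-yl)methyl]benzoate
Conditions: (TMSOCH2)2 (3 equiv), TMSOTf (10 mol %), CH2Cl2, −78 → −20 °C; pyridine, aq. NaHCO3
Reagents that add atoms: 1,2-bis(trimethylsilyloxy)ethane, C[Si](C)(C)OCCO[Si](C)(C)C
Why: Noyori ketalisation activates the dialkyl ketone at low temperature and closes the dioxolane with loss of hexamethyldisiloxane, under conditions too mild for acid-driven enol lactonisation onto the benzyl ester, and any transient aryl silyl ether should fall off in the aqueous work-up.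

Step 6
Reactants: 11 benzyl 2-hydroxy-4-methoxy-6-[(2-pentyl-1,3-dioxolan-2-yl)methyl]benzoate
Product: 12 2-hydroxy-4-methoxy-6-[(2-pentyl-1,3-dioxolan-2-yl)methyl]benzoic acid
Conditions: H2 (1 atm), Pd/C, EtOAc, rt; filtered, concentrated cold and used at once
Reagents that add atoms: none
Why: Hydrogenolysis of the benzyl ester on Pd/C is neutral and should free the acid without touching the dioxolane or the aryl methyl ether.

Step 7
Reactants: 1 hexanoyl chloride
Product: 13 N-methoxy-N-methylhexanamide
Conditions: MeNHOMe·HCl (1.1 equiv), pyridine (2.2 equiv), CH2Cl2, 0 °C → rt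
Reagents that add atoms: N,O-dimethylhydroxylamine hydrochloride, CNOC.Cl
Why: N-Acylation of the hydroxylamine by the acid chloride should give the Weinreb amide, whose chelated tetrahedral adduct later stops acylation at the ketone stage.

Step 8
Reactants: 14 methyl 2,4-dihydroxy-6-methylbenzoate
Product: 16 methyl 4-(benzyloxy)-2-methoxy-6-methylbenzoate, via methyl 4-(benzyloxy)-2-hydroxy-6-methylbenzoate 15 (not isolated)
Conditions: BnBr (1.0 equiv), K2CO3 (3 equiv), DMF, rt; then MeI (2 equiv), 50 °C
Reagents that add atoms: benzyl bromide, BrCc1ccccc1; iodomethane, CI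
Why: In two successive Williamson etherifications the free C4 hydroxyl should be benzylated first at room temperature because the C2 hydroxyl is hydrogen-bonded to the ester, and that hydroxyl is then methylated on warming.

Step 9
Reactants: 16 methyl 4-(benzyloxy)-2-methoxy-6-methylbenzoate; 13 N-methoxy-N-methylhexanamide
Product: 17 methyl 4-(benzyloxy)-2-methoxy-6-(2-oxoheptyl)benzoate
Conditions: LiN(iPr)2 (2.2 equiv, commercial solution), THF, −78 °C; 13 (1.2 equiv), −78 °C; AcOH, −78 °C
Reagents that add atoms: none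
Why: Lateral lithiation of the ortho-toluate followed by Weinreb ketone synthesis should work because the ester-stabilised benzylic anion acylates the amide, the chelated adduct survives until the cold acidic quench, and the second equivalent of base covers the acidic product.

Step 10
Reactants: 17 methyl 4-(benzyloxy)-2-methoxy-6-(2-oxoheptyl)benzoate
Product: 18 methyl 4-hydroxy-2-methoxy-6-(2-oxoheptyl)benzoate
Conditions: H2 (1 atm), Pd/C, EtOAc, rt
Reagents that add atoms: none
Why: Hydrogenolysis of the aryl benzyl ether on Pd/C should leave the aliphatic ketone and the methyl ester untouched under one atmosphere of hydrogen.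

Step 11
Reactants: 12 2-hydroxy-4-methoxy-6-[(2-pentyl-1,3-dioxolan-2-yl)methyl]benzoic acid; 18 methyl 4-hydroxy-2-methoxy-6-(2-oxoheptyl)benzoate
Product: 19 methyl 4-({2-hydroxy-4-methoxy-6-[(2-pentyl-1,3-dioxolan-2-yl)methyl]benzoyl}oxy)-2-methoxy-6-(2-oxoheptyl)benzoate
Conditions: 18 (1.1 equiv), DCC (1.2 equiv), DMAP (5 mol %), CH2Cl2, 0 °C → rt
Reagents that add atoms: none
Why: In this Steglich-type carbodiimide esterification, of the kind used for lichen depsides, the activated carboxyl of 12 should acylate the unhindered, acidic C4 phenol of 18, while the flanked, hydrogen-bonded 2-hydroxyl of 12 stays out and the ketal keeps the ketone from attacking the activated carboxyl.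

Step 12
Reactants: 19 methyl 4-({2-hydroxy-4-methoxy-6-[(2-pentyl-1,3-dioxolan-2-yl)methyl]benzoyl}oxy)-2-methoxy-6-(2-oxoheptyl)benzoate
Product: 20 gustastatin, methyl 4-{[2-hydroxy-4-methoxy-6-(2-oxoheptyl)benzoyl]oxy}-2-methoxy-6-(2-oxoheptyl)benzoate
Conditions: 1 M aq. HCl, THF, 0 °C → rt
Reagents that add atoms: water, O
Why: Acid-catalysed ketal hydrolysis under dilute, cold conditions should unmask the ketone while the aryl ester, the methyl ester and the ring B ketone remain intact.

**Compound list**

1 | hexanoyl chloride | CCCCCC(=O)Cl | starting material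
2 | trimethylsulfoxonium iodide | C[S+](C)(C)=O.[I-] | starting material
3 | dimethylsulfoxonium methylide | C=S(C)(C)=O | intermediate
4 | 1-[dimethyl(oxo)-λ6-sulfanylidene]heptan-2-one | CCCCCC(=O)C=S(C)(C)=O | intermediate
5 | 2,4-dimethoxybenzoic acid | COc1ccc(C(=O)O)c(OC)c1 | starting material
6 | 2,4-dimethoxy-6-(2-oxoheptyl)benzoic acid | CCCCCC(=O)Cc1cc(OC)cc(OC)c1C(=O)O | intermediate
7 | 6,8-dimethoxy-3-pentylisochromen-1-one | CCCCCC1=Cc2cc(OC)cc(OC)c2C(=O)O1 | intermediate
8 | 8-hydroxy-6-methoxy-3-pentylisochromen-1-one | CCCCCC1=Cc2cc(OC)cc(O)c2C(=O)O1 | intermediate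
9 | 2-hydroxy-4-methoxy-6-(2-oxoheptyl)benzoic acid | CCCCCC(=O)Cc1cc(OC)cc(O)c1C(=O)O | intermediate
10 | benzyl 2-hydroxy-4-methoxy-6-(2-oxoheptyl)benzoate | CCCCCC(=O)Cc1cc(OC)cc(O)c1C(=O)OCc1ccccc1 | intermediate
11 | benzyl 2-hydroxy-4-methoxy-6-[(2-pentyl-1,3-dioxolan-2-yl)methyl]benzoate | CCCCCC1(Cc2cc(OC)cc(O)c2C(=O)OCc2ccccc2)OCCO1 | intermediate
12 | 2-hydroxy-4-methoxy-6-[(2-pentyl-1,3-dioxolan-2-yl)methyl]benzoic acid | CCCCCC1(Cc2cc(OC)cc(O)c2C(=O)O)OCCO1 | intermediate
13 | N-methoxy-N-methylhexanamide | CCCCCC(=O)N(C)OC | intermediate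
14 | methyl 2,4-dihydroxy-6-methylbenzoate | Cc1cc(O)cc(O)c1C(=O)OC | starting material
15 | methyl 4-(benzyloxy)-2-hydroxy-6-methylbenzoate | Cc1cc(OCc2ccccc2)cc(O)c1C(=O)OC | intermediate
16 | methyl 4-(benzyloxy)-2-methoxy-6-methylbenzoate | Cc1cc(OCc2ccccc2)cc(OC)c1C(=O)OC | intermediate
17 | methyl 4-(benzyloxy)-2-methoxy-6-(2-oxoheptyl)benzoate | CCCCCC(=O)Cc1cc(OCc2ccccc2)cc(OC)c1C(=O)OC | intermediate
18 | methyl 4-hydroxy-2-methoxy-6-(2-oxoheptyl)benzoate | CCCCCC(=O)Cc1cc(O)cc(OC)c1C(=O)OC | intermediate
19 | methyl 4-({2-hydroxy-4-methoxy-6-[(2-pentyl-1,3-dioxolan-2-yl)methyl]benzoyl}oxy)-2-methoxy-6-(2-oxoheptyl)benzoate | CCCCCC1(Cc2cc(OC)cc(O)c2C(=O)Oc2cc(CC(=O)CCCCC)c(C(=O)OC)c(OC)c2)OCCO1 | intermediate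
20 | gustastatin | CCCCCC(=O)Cc1cc(OC)cc(O)c1C(=O)Oc1cc(CC(=O)CCCCC)c(C(=O)OC)c(OC)c1 | target

**Count and risk**

Total step count: 12. Longest linear sequence: 8 steps (steps 1, 2, 3, 4, 5, 6, 11, 12).

Steps most likely to fail:

Step 2. The electron-rich, ortho-substituted acid may metalate slowly, lose carbon dioxide, or stall at the open keto acid. The fallback builds the same bond by benzylic anion chemistry and sets out from 14. Exhaustive methylation (MeI, K2CO3, DMF, 60 °C) should give methyl 2,4-dimethoxy-6-methylbenzoate F1. Lateral lithiation with LiN(iPr)2 at −78 °C and acylation with 13 should give methyl 2,4-dimethoxy-6-(2-oxoheptyl)benzoate F2. Acid-catalysed enol lactonisation (TsOH, toluene, reflux, loss of methanol) then comes back to the route at 7.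

Step 11. The activated carboxyl may rearrange by O-to-N acyl shift, be intercepted by the free ring A hydroxyl, or lose its ketal through the neighbouring acid and close back to the lactone. The fallback protects the phenol and sets out from 11. MOMCl with NaH in DMF should give benzyl 4-methoxy-2-(methoxymethoxy)-6-[(2-pentyl-1,3-dioxolan-2-yl)methyl]benzoate F3. Hydrogenolysis on Pd/C should give 4-methoxy-2-(methoxymethoxy)-6-[(2-pentyl-1,3-dioxolan-2-yl)methyl]benzoic acid F4. Coupling with 18 (DCC, DMAP) should give methyl 2-methoxy-4-({4-methoxy-2-(methoxymethoxy)-6-[(2-pentyl-1,3-dioxolan-2-yl)methyl]benzoyl}oxy)-6-(2-oxoheptyl)benzoate F5. Aqueous HCl in THF at 40 °C removes both acetals and comes back to the route at 20.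

Step 12. Once freed, the ketone may enolise under acid and attack the aryl ester, expelling the ring B phenol, or the depside link may hydrolyse. The fallback uses a far more labile ketone mask and sets out from 10. Trimethyl orthoformate in MeOH with catalytic PPTS at rt should give benzyl 2-(2,2-dimethoxyheptyl)-6-hydroxy-4-methoxybenzoate F6. Hydrogenolysis on Pd/C in EtOAc containing Et3N should give 2-(2,2-dimethoxyheptyl)-6-hydroxy-4-methoxybenzoic acid F7. Coupling with 18 (DCC, DMAP) should give methyl 4-{[2-(2,2-dimethoxyheptyl)-6-hydroxy-4-methoxybenzoyl]oxy}-2-methoxy-6-(2-oxoheptyl)benzoate F8. PPTS in wet acetone at rt then comes back to the route at 20.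

Further compounds
F1 | step 2 | methyl 2,4-dimethoxy-6-methylbenzoate | Cc1cc(OC)cc(OC)c1C(=O)OC
F2 | step 2 | methyl 2,4-dimethoxy-6-(2-oxoheptyl)benzoate | CCCCCC(=O)Cc1cc(OC)cc(OC)c1C(=O)OC
F3 | step 11 | benzyl 4-methoxy-2-(methoxymethoxy)-6-[(2-pentyl-1,3-dioxolan-2-yl)methyl]benzoate | CCCCCC1(Cc2cc(OC)cc(OCOC)c2C(=O)OCc2ccccc2)OCCO1
F4 | step 11 | 4-methoxy-2-(methoxymethoxy)-6-[(2-pentyl-1,3-dioxolan-2-yl)methyl]benzoic acid | CCCCCC1(Cc2cc(OC)cc(OCOC)c2C(=O)O)OCCO1
F5 | step 11 | methyl 2-methoxy-4-({4-methoxy-2-(methoxymethoxy)-6-[(2-pentyl-1,3-dioxolan-2-yl)methyl]benzoyl}oxy)-6-(2-oxoheptyl)benzoate | CCCCCC1(Cc2cc(OC)cc(OCOC)c2C(=O)Oc2cc(CC(=O)CCCCC)c(C(=O)OC)c(OC)c2)OCCO1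
F6 | step 12 | benzyl 2-(2,2-dimethoxyheptyl)-6-hydroxy-4-methoxybenzoate | CCCCCC(OC)(OC)Cc1cc(OC)cc(O)c1C(=O)OCc1ccccc1
F7 | step 12 | 2-(2,2-dimethoxyheptyl)-6-hydroxy-4-methoxybenzoic acid | CCCCCC(OC)(OC)Cc1cc(OC)cc(O)c1C(=O)O
F8 | step 12 | methyl 4-{[2-(2,2-dimethoxyheptyl)-6-hydroxy-4-methoxybenzoyl]oxy}-2-methoxy-6-(2-oxoheptyl)benzoate | CCCCCC(OC)(OC)Cc1cc(OC)cc(O)c1C(=O)Oc1cc(CC(=O)CCCCC)c(C(=O)OC)c(OC)c1
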